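The route rests on cutting the pyran ring (ring C) of the isoflavan unit between C2 and C3 and carrying C4 as an aryl ketone. An O-methylthiomethyl deoxybenzoin is ionised at sulfur to an aryloxymethyl cation on O1, and the enol silane carbon C3 closes ring C onto C2 in one operation, giving an isoflavanone. The step exploits that C4 sits on ring A ortho to O1: the C4 carbonyl makes C3 nucleophilic within six-ring reach of O1–CH2, leaves C3 epimerisable for a later dynamic kinetic resolution, and deactivates ring A so that a biomimetic Friedel–Crafts union with the second chroman occurs at C5' of ring B.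

Key step: step 4

Remark on labels and assumptions: in the isoflavan unit, ring A is the 7-oxygenated benzo ring, ring C the pyran ring (O1, C2, C3, C4, C4a, C8a) and ring B the central 2'-hydroxy-4'-methoxyphenyl ring (C1'–C6'). In the second chroman, ring D is the benzo ring, ring F the pyran ring (C2'', C3'', C4'') and ring E the 2,3-dihydroxy-4-methoxyphenyl ring. Compounds 1, 3 and 9 are taken as commercial. C3 is carried racemic through 8 and 16 on purpose and is set in step 10.

Step 1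
Reactants: 1 1-[4-(benzyloxy)-2-hydroxyphenyl]ethan-1-one
Product: 2 1-[4-(benzyloxy)-2-[(methylsulfanyl)methoxy]phenyl]ethan-1-one
Conditions: NaH, MeSCH2Cl, NaI (cat.), DMF, 0 °C → rt
Reagents that add atoms: chloromethyl methyl sulfide, CSCCl
Why: Williamson O-alkylation of the sodium phenoxide with the reactive α-chloro sulfide installs an O,S-acetal that protects O1 during step 3 and carries the latent C2 electrophile.

Step 2
Reactants: 3 2-bromo-5-methoxyphenol
Product: 4 2-(benzyloxy)-1-bromo-4-methoxybenzene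
Conditions: BnBr, K2CO3, DMF, 50 °C
Reagents that add atoms: benzyl bromide, BrCc1ccccc1
Why: Williamson etherification protects the future 2'-OH of ring B as a benzyl ether that is removed in the final hydrogenolysis.

Step 3
Reactants: 2 1-[4-(benzyloxy)-2-[(methylsulfanyl)methoxy]phenyl]ethan-1-one; 4 2-(benzyloxy)-1-bromo-4-methoxybenzene
Product: 5 2-[2-(benzyloxy)-4-methoxyphenyl]-1-[4-(benzyloxy)-2-[(methylsulfanyl)methoxy]phenyl]ethan-1-one
Conditions: Pd2(dba)3 (2 mol%), XPhos (8 mol%), NaOtBu, toluene, 80 °C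
Reagents that add atoms: none
Why: Buchwald–Hartwig α-arylation of the methyl ketone enolate forms the C3–C1' bond; the ortho-benzyloxy group of 4 should disfavour a second arylation, and the O,S-acetal is base-stable.

Step 4
Reactants: 5 2-[2-(benzyloxy)-4-methoxyphenyl]-1-[4-(benzyloxy)-2-[(methylsulfanyl)methoxy]phenyl]ethan-1-one
Product: 8 racemic 7-(benzyloxy)-3-[2-(benzyloxy)-4-methoxyphenyl]chroman-4-one, via enol silane 6 (not isolated), via sulfonium triflate 7 (not isolated)
Conditions: TMSOTf, Et3N, CH2Cl2, 0 °C; then MeOTf, 2,6-di-tert-butyl-4-methylpyridine, 0 °C → rt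
Reagents that add atoms: none
Why: TMSOTf/Et3N converts the ketone into the (Z)-enol silane 6, MeOTf then methylates the thioether sulfur to sulfonium 7, which loses Me2S to an aryloxymethyl cation (O1=C2 oxocarbenium); the enol carbon C3 attacks C2 and the silyloxycarbenium collapses to ketone 8 with release of TMSOTf. The closest known reaction type is the Mukaiyama-type addition of enol silanes to oxocarbenium ions set free from O,S-acetals by S-alkylation (thioglycoside-type activation, as in C-glycosylation), here run intramolecularly. Ring C closes in a 6-(enolendo)-endo-trig mode through the conjugated C3=C4–C4a=C8a–O1=C2 array, geometrically an oxonia-6π closure. The new stereocentre C3 is formed racemic on purpose: as an α-aryl ketone carbon it is configurationally labile and is set, together with C4, by the dynamic kinetic resolution of step 10. The selectivity needed is C- over O-capture of the cation and S-methylation over reaction of MeOTf elsewhere; O-capture would give a 1,3-benzodioxine O,O-acetal that should re-ionise under the conditions whereas C–C bond formation is irreversible, and the dialkyl sulfide is by far the best nucleophile for MeOTf in 6.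

Step 5
Reactants: 9 2,3-dihydroxy-4-methoxybenzaldehyde
Product: 10 2,3-bis(benzyloxy)-4-methoxybenzaldehyde
Conditions: BnBr, K2CO3, DMF, 60 °C
Reagents that add atoms: benzyl bromide, BrCc1ccccc1
Why: double Williamson etherification masks both ring E phenols as benzyl ethers for the final hydrogenolysis.

Step 6
Reactants: 1 1-[4-(benzyloxy)-2-hydroxyphenyl]ethan-1-one; 10 2,3-bis(benzyloxy)-4-methoxybenzaldehyde
Product: 11 (E)-1-[4-(benzyloxy)-2-hydroxyphenyl]-3-[2,3-bis(benzyloxy)-4-methoxyphenyl]prop-2-en-1-one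
Conditions: KOH, EtOH, rt; then AcOH
Reagents that add atoms: none
Why: Claisen–Schmidt condensation (aldol addition, then E1cB dehydration) gives the thermodynamically favoured E-chalcone.

Step 7
Reactants: 11 (E)-1-[4-(benzyloxy)-2-hydroxyphenyl]-3-[2,3-bis(benzyloxy)-4-methoxyphenyl]prop-2-en-1-one
Product: 13 7-(benzyloxy)-3-[2,3-bis(benzyloxy)-4-methoxyphenyl]-4H-chromen-4-one, via acetal 12 (not isolated)
Conditions: Tl(NO3)3·3H2O, MeOH/HC(OMe)3, rt; then 10% HCl, MeOH, 60 °C
Reagents that add atoms: none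
Why: oxidative 1,2-aryl migration of the chalcone (oxythallation of the enone, shift of the electron-rich ring E from Cβ to Cα, giving acetal 12) followed by acid cyclisation of the 2-hydroxyphenyl ketone onto the acetal carbon with loss of methanol gives the isoflavone.

Step 8
Reactants: 13 7-(benzyloxy)-3-[2,3-bis(benzyloxy)-4-methoxyphenyl]-4H-chromen-4-one
Product: 15 (3R,4R)-7-(benzyloxy)-3-[2,3-bis(benzyloxy)-4-methoxyphenyl]chroman-4-ol, via isoflavanone 14 (not isolated)
Conditions: RuCl[(R,R)-TsDPEN](p-cymene) (5 mol%), HCO2H/Et3N (5:2), EtOAc, 45 °C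
Reagents that add atoms: none
Why: Noyori-type asymmetric transfer hydrogenation; Ru–H conjugate reduction gives the racemising isoflavanone 14, whose ketone is reduced under dynamic kinetic resolution, the (R,R)-ligand fixing C4 as R and hydride delivery anti to ring E giving the 3,4-cis (3R,4R) alcohol.

Step 9
Reactants: 8 racemic 7-(benzyloxy)-3-[2-(benzyloxy)-4-methoxyphenyl]chroman-4-one; 15 (3R,4R)-7-(benzyloxy)-3-[2,3-bis(benzyloxy)-4-methoxyphenyl]chroman-4-ol
Product: 16 7-(benzyloxy)-3-{2-(benzyloxy)-5-[(3R,4S)-7-(benzyloxy)-3-[2,3-bis(benzyloxy)-4-methoxyphenyl]chroman-4-yl]-4-methoxyphenyl}chroman-4-one (both C3 epimers)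
Conditions: TfOH (5 mol%), CH2Cl2/(CF3)2CHOH (4:1), −30 → 0 °C, 8 (3 equiv), slow addition of 15
Reagents that add atoms: none
Why: Friedel–Crafts benzylation; acid ionises the para-alkoxybenzylic alcohol to the C4'' cation, which is captured by ring B of 8 at C5' (para to OBn, ortho to OMe; ring A is deactivated by its conjugated C4 ketone) anti to ring E on C3'', setting C4'' as S (3'',4''-trans).

Step 10
Reactants: 16 7-(benzyloxy)-3-{2-(benzyloxy)-5-[(3R,4S)-7-(benzyloxy)-3-[2,3-bis(benzyloxy)-4-methoxyphenyl]chroman-4-yl]-4-methoxyphenyl}chroman-4-one (both C3 epimers)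
Product: 17 (3R,4R)-7-(benzyloxy)-3-{2-(benzyloxy)-5-[(3R,4S)-7-(benzyloxy)-3-[2,3-bis(benzyloxy)-4-methoxyphenyl]chroman-4-yl]-4-methoxyphenyl}chroman-4-ol
Conditions: RuCl[(R,R)-TsDPEN](p-cymene) (5 mol%), HCO2H/Et3N (5:2), EtOAc, 45 °C
Reagents that add atoms: none
Why: Noyori-type asymmetric transfer hydrogenation with dynamic kinetic resolution; C3 epimerises through the enol of the α-aryl ketone, the (R,R)-catalyst reduces the (3R)-ketone faster and sets C4 as R with the 3,4-cis relationship, so both epimers of 16 should converge on the (3R,4R) alcohol while C3'' and C4'' are untouched.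

Step 11
Reactants: 17 (3R,4R)-7-(benzyloxy)-3-{2-(benzyloxy)-5-[(3R,4S)-7-(benzyloxy)-3-[2,3-bis(benzyloxy)-4-methoxyphenyl]chroman-4-yl]-4-methoxyphenyl}chroman-4-ol
Product: 18 (3R)-3-{5-[(3R,4S)-3-(2,3-dihydroxy-4-methoxyphenyl)-7-hydroxychroman-4-yl]-2-hydroxy-4-methoxyphenyl}chroman-7-ol
Conditions: H2 (1 atm), 10% Pd/C, EtOH/EtOAc, AcOH (cat.), rt → 40 °C
Reagents that add atoms: none
Why: catalytic hydrogenolysis cleaves the five O-benzyl ethers and the electron-rich benzylic C4–OH bond (deoxygenation to C4H2) without touching C3, C3'' or C4''.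

Compound list
1 | 1-[4-(benzyloxy)-2-hydroxyphenyl]ethan-1-one | CC(=O)c1ccc(OCc2ccccc2)cc1O | starting material
2 | 1-[4-(benzyloxy)-2-[(methylsulfanyl)methoxy]phenyl]ethan-1-one | CC(=O)c1ccc(OCc2ccccc2)cc1OCSC | intermediate
3 | 2-bromo-5-methoxyphenol | COc1ccc(Br)c(O)c1 | starting material
4 | 2-(benzyloxy)-1-bromo-4-methoxybenzene | COc1ccc(Br)c(OCc2ccccc2)c1 | intermediate
5 | 2-[2-(benzyloxy)-4-methoxyphenyl]-1-[4-(benzyloxy)-2-[(methylsulfanyl)methoxy]phenyl]ethan-1-one | COc1ccc(CC(=O)c2ccc(OCc3ccccc3)cc2OCSC)c(OCc2ccccc2)c1 | intermediate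
6 | (Z)-trimethylsilyl enol ether of 5 | COc1ccc(/C=C(\O[Si](C)(C)C)c2ccc(OCc3ccccc3)cc2OCSC)c(OCc2ccccc2)c1 | intermediate
7 | ({5-(benzyloxy)-2-[(Z)-2-[2-(benzyloxy)-4-methoxyphenyl]-1-(trimethylsilyloxy)ethenyl]phenoxy}methyl)dimethylsulfonium trifluoromethanesulfonate | COc1ccc(/C=C(\O[Si](C)(C)C)c2ccc(OCc3ccccc3)cc2OC[S+](C)C)c(OCc2ccccc2)c1.[O-]S(=O)(=O)C(F)(F)F | intermediate
8 | racemic 7-(benzyloxy)-3-[2-(benzyloxy)-4-methoxyphenyl]chroman-4-one | COc1ccc(C2COc3cc(OCc4ccccc4)ccc3C2=O)c(OCc2ccccc2)c1 | intermediate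
9 | 2,3-dihydroxy-4-methoxybenzaldehyde | COc1ccc(C=O)c(O)c1O | starting material
10 | 2,3-bis(benzyloxy)-4-methoxybenzaldehyde | COc1ccc(C=O)c(OCc2ccccc2)c1OCc1ccccc1 | intermediate
11 | (E)-1-[4-(benzyloxy)-2-hydroxyphenyl]-3-[2,3-bis(benzyloxy)-4-methoxyphenyl]prop-2-en-1-one | COc1ccc(/C=C/C(=O)c2ccc(OCc3ccccc3)cc2O)c(OCc2ccccc2)c1OCc1ccccc1 | intermediate
12 | racemic 1-[4-(benzyloxy)-2-hydroxyphenyl]-2-[2,3-bis(benzyloxy)-4-methoxyphenyl]-3,3-dimethoxypropan-1-one | COc1ccc(C(C(OC)OC)C(=O)c2ccc(OCc3ccccc3)cc2O)c(OCc2ccccc2)c1OCc1ccccc1 | intermediate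
13 | 7-(benzyloxy)-3-[2,3-bis(benzyloxy)-4-methoxyphenyl]-4H-chromen-4-one | COc1ccc(-c2coc3cc(OCc4ccccc4)ccc3c2=O)c(OCc2ccccc2)c1OCc1ccccc1 | intermediate
14 | racemic 7-(benzyloxy)-3-[2,3-bis(benzyloxy)-4-methoxyphenyl]chroman-4-one | COc1ccc(C2COc3cc(OCc4ccccc4)ccc3C2=O)c(OCc2ccccc2)c1OCc1ccccc1 | intermediate
15 | (3R,4R)-7-(benzyloxy)-3-[2,3-bis(benzyloxy)-4-methoxyphenyl]chroman-4-ol | O[C@H]1c2ccc(OCc3ccccc3)cc2OC[C@H]1c1ccc(OC)c(OCc2ccccc2)c1OCc1ccccc1 | intermediate
16 | 7-(benzyloxy)-3-{2-(benzyloxy)-5-[(3R,4S)-7-(benzyloxy)-3-[2,3-bis(benzyloxy)-4-methoxyphenyl]chroman-4-yl]-4-methoxyphenyl}chroman-4-one (both C3 epimers) | COc1cc(OCc2ccccc2)c(C2COc3cc(OCc4ccccc4)ccc3C2=O)cc1[C@@H]1c2ccc(OCc3ccccc3)cc2OC[C@H]1c1ccc(OC)c(OCc2ccccc2)c1OCc1ccccc1 | intermediate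
17 | (3R,4R)-7-(benzyloxy)-3-{2-(benzyloxy)-5-[(3R,4S)-7-(benzyloxy)-3-[2,3-bis(benzyloxy)-4-methoxyphenyl]chroman-4-yl]-4-methoxyphenyl}chroman-4-ol | COc1cc(OCc2ccccc2)c([C@@H]2COc3cc(OCc4ccccc4)ccc3[C@@H]2O)cc1[C@@H]1c2ccc(OCc3ccccc3)cc2OC[C@H]1c1ccc(OC)c(OCc2ccccc2)c1OCc1ccccc1 | intermediate
18 | (3R)-3-{5-[(3R,4S)-3-(2,3-dihydroxy-4-methoxyphenyl)-7-hydroxychroman-4-yl]-2-hydroxy-4-methoxyphenyl}chroman-7-ol | COc1cc(O)c([C@@H]2COc3cc(O)ccc3C2)cc1[C@@H]1c2ccc(O)cc2OC[C@H]1c1ccc(OC)c(O)c1O | target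

Total step count: 11. Longest linear sequence: 7 steps (steps 5, 6, 7, 8, 9, 10, 11).

Steps most likely to fail

Step 9. The C4'' cation may be consumed by the electron-rich rings D and E of a second molecule of 15. It may also lose the C3'' proton to an isoflav-3-ene, which would erode C3'' on re-protonation, or be trapped by the 2-benzyloxy oxygen of ring E. The bulky, only moderately nucleophilic ketone 8 cannot be used in large excess to outrun these paths. The fallback moves the union to a small, cheap and more nucleophilic arene and builds ring C afterwards. It sets out from 15, which is ionised under the same acid catalysis in the presence of a large excess of phenol 3; attack para to the free hydroxyl should give 2-bromo-4-{(3R,4S)-7-(benzyloxy)-3-[2,3-bis(benzyloxy)-4-methoxyphenyl]chroman-4-yl}-5-methoxyphenol F1. Benzylation (BnBr, K2CO3) gives the benzyl ether F2. α-Arylation of ketone 2 with this bromide under the conditions of step 3 gives the deoxybenzoin F3. Enol silylation to the enol silane F4 and S-methylation to the sulfonium triflate F5, as in step 4, then close ring C, and the fallback comes back to the route at 16.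

Step 4. The cation may be captured at oxygen instead of carbon (1,3-benzodioxine formation that fails to revert), the enol silane may be desilylated before ionisation, or intermolecular alkylation may compete. The fallback keeps the same ring closure but uses a softer, longer-lived thionium electrophile (Pummerer cyclisation). It sets out from 5, which is oxidised with NaIO4 to the sulfoxide F6. TFAA and 2,6-lutidine, then SnCl4, generate the thionium ion on O1–CH, which the ketone enol carbon C3 should attack to give the 2-(methylsulfanyl)isoflavanone F7. Elimination of methanethiol with DBU gives the isoflavone F8, and 1,4-reduction with LiBH(s-Bu)3 at −78 °C comes back to the route at 8.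

Step 11. Acid-assisted ionisation at C4 with loss of the C3 proton would give an isoflav-3-ene, whose unselective hydrogenation would scramble C3; alternatively the C4–O hydrogenolysis may stall. The fallback separates debenzylation from deoxygenation and traps the C4 cation intramolecularly. It sets out from 17, which is debenzylated with H2 and Pd/C in EtOAc/MeOH without acid to the pentaphenolic isoflavan-4-ol F9. Dilute HCl then closes the ring B 2'-hydroxyl onto C4, a cyclisation that should outrun proton loss and retain C3, giving the cis-fused pterocarpan F10. Hydrogenolysis of its benzylic aryl ether bond (H2, Pd/C, AcOH) comes back to the route at 18.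

Further compounds
F1 | step 9 | 2-bromo-4-{(3R,4S)-7-(benzyloxy)-3-[2,3-bis(benzyloxy)-4-methoxyphenyl]chroman-4-yl}-5-methoxyphenol | COc1cc(O)c(Br)cc1[C@@H]1c2ccc(OCc3ccccc3)cc2OC[C@H]1c1ccc(OC)c(OCc2ccccc2)c1OCc1ccccc1
F2 | step 9 | (3R,4S)-7-(benzyloxy)-4-[4-(benzyloxy)-5-bromo-2-methoxyphenyl]-3-[2,3-bis(benzyloxy)-4-methoxyphenyl]chroman | COc1cc(OCc2ccccc2)c(Br)cc1[C@@H]1c2ccc(OCc3ccccc3)cc2OC[C@H]1c1ccc(OC)c(OCc2ccccc2)c1OCc1ccccc1
F3 | step 9 | 2-{2-(benzyloxy)-5-[(3R,4S)-7-(benzyloxy)-3-[2,3-bis(benzyloxy)-4-methoxyphenyl]chroman-4-yl]-4-methoxyphenyl}-1-[4-(benzyloxy)-2-[(methylsulfanyl)methoxy]phenyl]ethan-1-one | COc1cc(OCc2ccccc2)c(CC(=O)c2ccc(OCc3ccccc3)cc2OCSC)cc1[C@@H]1c2ccc(OCc3ccccc3)cc2OC[C@H]1c1ccc(OC)c(OCc2ccccc2)c1OCc1ccccc1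
F4 | step 9 | (Z)-trimethylsilyl enol ether of F3 | COc1cc(OCc2ccccc2)c(/C=C(\O[Si](C)(C)C)c2ccc(OCc3ccccc3)cc2OCSC)cc1[C@@H]1c2ccc(OCc3ccccc3)cc2OC[C@H]1c1ccc(OC)c(OCc2ccccc2)c1OCc1ccccc1
F5 | step 9 | S,S-dimethylsulfonium trifluoromethanesulfonate of F4 | COc1cc(OCc2ccccc2)c(/C=C(\O[Si](C)(C)C)c2ccc(OCc3ccccc3)cc2OC[S+](C)C)cc1[C@@H]1c2ccc(OCc3ccccc3)cc2OC[C@H]1c1ccc(OC)c(OCc2ccccc2)c1OCc1ccccc1.[O-]S(=O)(=O)C(F)(F)F
F6 | step 4 | 2-[2-(benzyloxy)-4-methoxyphenyl]-1-[4-(benzyloxy)-2-[(methanesulfinyl)methoxy]phenyl]ethan-1-one | COc1ccc(CC(=O)c2ccc(OCc3ccccc3)cc2OCS(C)=O)c(OCc2ccccc2)c1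
F7 | step 4 | 7-(benzyloxy)-3-[2-(benzyloxy)-4-methoxyphenyl]-2-(methylsulfanyl)chroman-4-one (mixture of stereoisomers) | COc1ccc(C2C(SC)Oc3cc(OCc4ccccc4)ccc3C2=O)c(OCc2ccccc2)c1
F8 | step 4 | 7-(benzyloxy)-3-[2-(benzyloxy)-4-methoxyphenyl]-4H-chromen-4-one | COc1ccc(-c2coc3cc(OCc4ccccc4)ccc3c2=O)c(OCc2ccccc2)c1
F9 | step 11 | (3R,4R)-3-{5-[(3R,4S)-3-(2,3-dihydroxy-4-methoxyphenyl)-7-hydroxychroman-4-yl]-2-hydroxy-4-methoxyphenyl}chroman-4,7-diol | COc1cc(O)c([C@@H]2COc3cc(O)ccc3[C@@H]2O)cc1[C@@H]1c2ccc(O)cc2OC[C@H]1c1ccc(OC)c(O)c1O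
F10 | step 11 | (6aR,11aR)-8-[(3R,4S)-3-(2,3-dihydroxy-4-methoxyphenyl)-7-hydroxychroman-4-yl]-9-methoxypterocarpan-3-ol | COc1cc2c(cc1[C@@H]3c4ccc(O)cc4OC[C@H]3c3ccc(OC)c(O)c3O)[C@@H]3COc4cc(O)ccc4[C@@H]3O2
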